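The route rests on disconnecting the C1′–O bond of the tertiary carbinol while reconnecting C1′ to C5′. The key step exploits the carbocycle's homoallylic array C1′(OH)–C6′–C5′=C4′(Me), from which the vicinal C4′ chloride and C5′ bromide descend: it is the opened form of a bicyclo[3.1.0]hexane. In one operation, acid protonates a 4′-methylene group, the internal C1′–C5′ cyclopropane bond breaks, the five-membered ring becomes the cyclohexene and water enters at C1′ with inversion, fixing C1′ relative to the pyran. The precursor is the complete bromohydroxypyran carrying at C6 a 4′-methylenebicyclo[3.1.0]hexan-1′-yl group as one cyclopropane diastereomer, secured by hydroxyl-directed cyclopropanation.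

Key step: step 14

Remark: locants used throughout are pyran O1, C2 (CMe2), C3 (CHBr), C4, C5 (CHO), C6 (CMe) and carbocycle C1′ (bonded to C6) to C6′; methyl (R)-glycidate, the 2-methylprop-1-enyl Grignard solution and 3-bromocyclopent-2-en-1-one are assumed to be purchasable.

Step 1
Reactants: 1 methyl (2R)-oxirane-2-carboxylate; 2 (2-methylprop-1-en-1-yl)magnesium bromide
Product: 3 methyl (2R)-2-hydroxy-5-methylhex-4-enoate
Conditions: CuI (10 mol %), THF, −40 °C
Reagents that add atoms: none
Why: Copper-catalysed SN2 opening of the epoxide at its unsubstituted carbon by the alkenyl Grignard reagent should give the α-hydroxy ester without touching the chiral-pool stereocentre that becomes C5.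

Step 2
Reactants: 3 methyl (2R)-2-hydroxy-5-methylhex-4-enoate
Product: 4 (2R)-2-hydroxy-N-methoxy-N,5-dimethylhex-4-enamide
Conditions: MeNHOMe·HCl, i-PrMgCl, THF, −20 to 0 °C
Reagents that add atoms: N,O-dimethylhydroxylamine hydrochloride, CNOC.Cl
Why: Aminolysis of the ester by the chloromagnesium amide (Weinreb amide formation) tolerates the hydroxyl as its magnesium alkoxide and should leave the stereocentre intact.

Step 3
Reactants: 4 (2R)-2-hydroxy-N-methoxy-N,5-dimethylhex-4-enamide
Product: 5 (3R)-3-hydroxy-6-methylhept-5-en-2-one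
Conditions: MeMgBr (3 equiv), THF, −78 to 0 °C
Reagents that add atoms: methylmagnesium bromide, C[Mg]Br
Why: Weinreb ketone synthesis, in which magnesium chelation prevents a second addition and the α-alkoxide guards the stereocentre against enolisation.

Step 4
Reactants: 6 3-bromocyclopent-2-en-1-one
Product: 7 (1S)-3-bromocyclopent-2-en-1-ol
Conditions: (R)-Me-CBS (10 mol %), BH3·SMe2, THF, −20 °C
Reagents that add atoms: none
Why: Corey–Bakshi–Shibata reduction, in which the bromoalkene arm acts as the large substituent, so the (R)-catalyst should give the (S)-allylic alcohol that later directs the cyclopropanation.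

Step 5
Reactants: 7 (1S)-3-bromocyclopent-2-en-1-ol
Product: 8 {[(1S)-3-bromocyclopent-2-en-1-yl]oxy}triethylsilane
Conditions: TESCl, imidazole, CH2Cl2, 0 °C
Reagents that add atoms: chlorotriethylsilane, CC[Si](Cl)(CC)CC
Why: Standard silylation masks the hydroxyl for the halogen–metal exchange with a group that can later be removed beside a TBS ether.

Step 6
Reactants: 8 {[(1S)-3-bromocyclopent-2-en-1-yl]oxy}triethylsilane; 5 (3R)-3-hydroxy-6-methylhept-5-en-2-one
Product: 12 (2R,3R)-6-methyl-2-[(3S)-3-(triethylsilyloxy)cyclopent-1-en-1-yl]hept-5-ene-2,3-diol, via alkenyllithium 9 (not isolated), via alkenylmagnesium bromide 10 (not isolated), via bromomagnesium alkoxide 11 (not isolated)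
Conditions: 8: t-BuLi (2 equiv), Et2O/THF, −78 °C, then MgBr2·OEt2; 5: EtMgBr (1 equiv), THF, −78 °C; combine, −78 to −20 °C
Reagents that add atoms: none
Why: Bromine–lithium exchange and transmetalation give an alkenyl Grignard reagent that should add to the ketone under Cram chelation control, on the face of the five-membered magnesium chelate opposite the CH2 side chain, which sets the carbinol (future C6) as 2R with the two oxygens syn.

Step 7
Reactants: 12 (2R,3R)-6-methyl-2-[(3S)-3-(triethylsilyloxy)cyclopent-1-en-1-yl]hept-5-ene-2,3-diol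
Product: 13 (2R,3R)-3-(tert-butyldimethylsilyloxy)-6-methyl-2-[(3S)-3-(triethylsilyloxy)cyclopent-1-en-1-yl]hept-5-en-2-ol
Conditions: TBSOTf (1.05 equiv), 2,6-lutidine, CH2Cl2, −78 °C
Reagents that add atoms: tert-butyldimethylsilyl trifluoromethanesulfonate, CC(C)(C)[Si](C)(C)OS(=O)(=O)C(F)(F)F
Why: Chemoselective silylation of the secondary hydroxyl over the hindered tertiary one blocks 5-endo participation of this oxygen in the next step and protects it through the later oxidation.

Step 8
Reactants: 13 (2R,3R)-3-(tert-butyldimethylsilyloxy)-6-methyl-2-[(3S)-3-(triethylsilyloxy)cyclopent-1-en-1-yl]hept-5-en-2-ol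
Product: 14 (3R,5R,6R)-3-bromo-5-(tert-butyldimethylsilyloxy)-2,2,6-trimethyl-6-[(3S)-3-(triethylsilyloxy)cyclopent-1-en-1-yl]oxane
Conditions: TBCO, MeNO2, 0 °C, dark
Reagents that add atoms: 2,4,4,6-tetrabromocyclohexa-2,5-dien-1-one, BrC1=CC(Br)(Br)C=C(Br)C1=O
Why: Bromoetherification of the tertiary alcohol onto the more electron-rich isopropylidene alkene (6-endo, Markovnikov) through a chair transition state with the cyclopentenyl group equatorial and anti opening of the bromonium ion should place bromine equatorial, that is C3 R.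

Step 9
Reactants: 14 (3R,5R,6R)-3-bromo-5-(tert-butyldimethylsilyloxy)-2,2,6-trimethyl-6-[(3S)-3-(triethylsilyloxy)cyclopent-1-en-1-yl]oxane
Product: 15 (1S)-3-[(3R,5R,6R)-3-bromo-5-(tert-butyldimethylsilyloxy)-2,2,6-trimethyloxan-6-yl]cyclopent-2-en-1-ol
Conditions: PPTS (cat.), MeOH, 0 °C
Reagents that add atoms: none
Why: Mild acid methanolysis should cleave the unhindered secondary triethylsilyl ether while the hindered TBS ether, the bromide and the cyclic ether survive.

Step 10
Reactants: 15 (1S)-3-[(3R,5R,6R)-3-bromo-5-(tert-butyldimethylsilyloxy)-2,2,6-trimethyloxan-6-yl]cyclopent-2-en-1-ol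
Product: 16 (1′R,4′S,5′R)-1′-[(3R,5R,6R)-3-bromo-5-(tert-butyldimethylsilyloxy)-2,2,6-trimethyloxan-6-yl]bicyclo[3.1.0]hexan-4′-ol
Conditions: Et2Zn, CH2I2, CH2Cl2, 0 °C
Reagents that add atoms: diiodomethane, ICI
Why: Hydroxyl-directed Simmons–Smith cyclopropanation (Furukawa reagent) delivers the methylene to the alkene face cis to the C4′ hydroxyl, which sets C1′ and C5′ as one diastereomer.

Step 11
Reactants: 16 (1′R,4′S,5′R)-1′-[(3R,5R,6R)-3-bromo-5-(tert-butyldimethylsilyloxy)-2,2,6-trimethyloxan-6-yl]bicyclo[3.1.0]hexan-4′-ol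
Product: 17 (1′R,5′R)-1′-[(3R,5R,6R)-3-bromo-5-(tert-butyldimethylsilyloxy)-2,2,6-trimethyloxan-6-yl]bicyclo[3.1.0]hexan-4′-one
Conditions: TPAP (5 mol %), NMO, 4 Å MS, CH2Cl2, rt
Reagents that add atoms: none
Why: Ley–Griffith oxidation converts the secondary cyclopropylcarbinol into the ketone under neutral conditions that spare the silyl ether, the bromide and the cyclopropane.

Step 12
Reactants: 17 (1′R,5′R)-1′-[(3R,5R,6R)-3-bromo-5-(tert-butyldimethylsilyloxy)-2,2,6-trimethyloxan-6-yl]bicyclo[3.1.0]hexan-4′-one
Product: 18 (3R,5R,6R)-3-bromo-5-(tert-butyldimethylsilyloxy)-2,2,6-trimethyl-6-[(1′R,5′S)-4′-methylidenebicyclo[3.1.0]hexan-1′-yl]oxane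
Conditions: Ph3PCH3Br, KOt-Bu, THF, 0 °C to rt
Reagents that add atoms: methyltriphenylphosphonium bromide, C[P+](c1ccccc1)(c1ccccc1)c1ccccc1.[Br-]
Why: Wittig methylenation of the cyclopropyl ketone, the classical conversion of sabina ketone into sabinene, installs the exocyclic alkene without touching the ring fusion or the equatorial bromide.

Step 13
Reactants: 18 (3R,5R,6R)-3-bromo-5-(tert-butyldimethylsilyloxy)-2,2,6-trimethyl-6-[(1′R,5′S)-4′-methylidenebicyclo[3.1.0]hexan-1′-yl]oxane
Product: 19 (3R,5R,6R)-3-bromo-2,2,6-trimethyl-6-[(1′R,5′S)-4′-methylidenebicyclo[3.1.0]hexan-1′-yl]oxan-5-ol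
Conditions: TBAF, THF, rt
Reagents that add atoms: none
Why: Fluoride-induced desilylation frees the C5 hydroxyl, so the key step starts from the unprotected bromohydroxypyran and no protecting group remains to be removed afterwards.

Step 14
Reactants: 19 (3R,5R,6R)-3-bromo-2,2,6-trimethyl-6-[(1′R,5′S)-4′-methylidenebicyclo[3.1.0]hexan-1′-yl]oxan-5-ol
Product: 21 (3R,5R,6S)-3-bromo-6-[(1′R)-1′-hydroxy-4′-methylcyclohex-3′-en-1′-yl]-2,2,6-trimethyloxan-5-ol, via cyclopropylcarbinyl cation 20 (not isolated)
Conditions: HClO4 (0.1 M), THF–H2O (3:1), 0 °C to rt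
Reagents that add atoms: water, O
Why: Protonation of the exocyclic methylene gives the tertiary C4′ cyclopropylcarbinyl cation 20, whose charge is relayed into the internal C1′–C5′ bond, and water displaces C5′ at C1′ from the rear as that bond becomes the C4′=C5′ alkene. The closest known reaction type is the cyclopropylcarbinyl–homoallyl rearrangement with solvent capture, as in the acid hydration of sabinene to terpinen-4-ol. The six-membered ring is not closed by a new ring bond: it arises by ring enlargement when the zero-atom bridge of the bicyclo[3.1.0]hexane is cut, and the only bond formed is the exocyclic C1′–O bond in an SN2-like homoallylic displacement. The new stereocentre C1′ is controlled by the cyclopropane configuration from step 10, which is transferred with inversion (hydroxyl anti to the departing C5′). The step needs internal rather than external cyclopropane cleavage, secured because charge then develops at tertiary C1′ and not at primary C6′, and it needs capture rather than proton loss or a free cation, secured by high water activity, a non-nucleophilic counter-ion, low temperature and the electron-withdrawing C6 oxygen, which makes C1′–C5′ cleavage depend on nucleophilic assistance. The secondary bromide and the ether ring should be inert to the dilute acid, any internal trapping of C4′ by the C5 hydroxyl is reversible, and re-protonation of the product's trisubstituted alkene is far slower than protonation of the cyclopropyl-substituted methylene group.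

Step 15
Reactants: 21 (3R,5R,6S)-3-bromo-6-[(1′R)-1′-hydroxy-4′-methylcyclohex-3′-en-1′-yl]-2,2,6-trimethyloxan-5-ol
Product: 22 (3R,5R,6S)-3-bromo-6-[(1′R,4′S,5′S)-5′-bromo-4′-methyl-7′-oxabicyclo[2.2.1]heptan-1′-yl]-2,2,6-trimethyloxan-5-ol
Conditions: NBS, CH2Cl2, 0 °C, dark
Reagents that add atoms: N-bromosuccinimide, O=C1CCC(=O)N1Br
Why: Bromoetherification as in the conversion of terpinen-4-ol into 2-bromo-1,4-cineole: with the pyranyl group equatorial and the C1′ hydroxyl axial, the hydroxyl opens the bromonium ion formed on the opposite face at tertiary C4′, which sets C5′ (bromine anti to the bridging oxygen) and fixes the C4′ face.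

Step 16
Reactants: 22 (3R,5R,6S)-3-bromo-6-[(1′R,4′S,5′S)-5′-bromo-4′-methyl-7′-oxabicyclo[2.2.1]heptan-1′-yl]-2,2,6-trimethyloxan-5-ol
Product: 23 (3R,5R,6S)-3-bromo-6-[(1′R,4′S,5′S)-5′-bromo-4′-chloro-1′-hydroxy-4′-methylcyclohexyl]-2,2,6-trimethyloxan-5-ol
Conditions: TiCl4 (2.2 equiv), CH2Cl2, −78 °C
Reagents that add atoms: titanium tetrachloride, Cl[Ti](Cl)(Cl)Cl
Why: Lewis-acid cleavage of the strained bridging ether at tertiary C4′ with neighbouring-group participation of the anti C5′ bromine, chloride being returned from titanium to the face the oxygen leaves, should give net retention at C4′ (chlorine cis to the C1′ hydroxyl and trans to bromine).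

Compound list
1 | methyl (2R)-oxirane-2-carboxylate (methyl (R)-glycidate) | COC(=O)[C@H]1CO1 | starting material
2 | (2-methylprop-1-en-1-yl)magnesium bromide (THF solution) | CC(C)=C[Mg]Br | starting material
3 | methyl (2R)-2-hydroxy-5-methylhex-4-enoate | COC(=O)[C@H](O)CC=C(C)C | intermediate
4 | (2R)-2-hydroxy-N-methoxy-N,5-dimethylhex-4-enamide | CON(C)C(=O)[C@H](O)CC=C(C)C | intermediate
5 | (3R)-3-hydroxy-6-methylhept-5-en-2-one | CC(=O)[C@H](O)CC=C(C)C | intermediate
6 | 3-bromocyclopent-2-en-1-one | O=C1CCC(Br)=C1 | starting material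
7 | (1S)-3-bromocyclopent-2-en-1-ol | O[C@H]1CCC(Br)=C1 | intermediate
8 | {[(1S)-3-bromocyclopent-2-en-1-yl]oxy}triethylsilane | CC[Si](CC)(CC)O[C@H]1CCC(Br)=C1 | intermediate
9 | [(3S)-3-(triethylsilyloxy)cyclopent-1-en-1-yl]lithium | CC[Si](CC)(CC)O[C@H]1CCC([Li])=C1 | intermediate (not isolated)
10 | [(3S)-3-(triethylsilyloxy)cyclopent-1-en-1-yl]magnesium bromide | CC[Si](CC)(CC)O[C@H]1CCC([Mg]Br)=C1 | intermediate (not isolated)
11 | bromomagnesium (3R)-6-methyl-2-oxohept-5-en-3-olate (alkoxide of 5) | CC(=O)[C@H](O[Mg]Br)CC=C(C)C | intermediate (not isolated)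
12 | (2R,3R)-6-methyl-2-[(3S)-3-(triethylsilyloxy)cyclopent-1-en-1-yl]hept-5-ene-2,3-diol | O[C@](C)(C1=C[C@@H](O[Si](CC)(CC)CC)CC1)[C@H](O)CC=C(C)C | intermediate
13 | (2R,3R)-3-(tert-butyldimethylsilyloxy)-6-methyl-2-[(3S)-3-(triethylsilyloxy)cyclopent-1-en-1-yl]hept-5-en-2-ol | O[C@](C)(C1=C[C@@H](O[Si](CC)(CC)CC)CC1)[C@H](O[Si](C)(C)C(C)(C)C)CC=C(C)C | intermediate
14 | (3R,5R,6R)-3-bromo-5-(tert-butyldimethylsilyloxy)-2,2,6-trimethyl-6-[(3S)-3-(triethylsilyloxy)cyclopent-1-en-1-yl]oxane | CC1(C)O[C@](C)(C2=C[C@@H](O[Si](CC)(CC)CC)CC2)[C@H](O[Si](C)(C)C(C)(C)C)C[C@H]1Br | intermediate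
15 | (1S)-3-[(3R,5R,6R)-3-bromo-5-(tert-butyldimethylsilyloxy)-2,2,6-trimethyloxan-6-yl]cyclopent-2-en-1-ol | CC1(C)O[C@](C)(C2=C[C@@H](O)CC2)[C@H](O[Si](C)(C)C(C)(C)C)C[C@H]1Br | intermediate
16 | (1′R,4′S,5′R)-1′-[(3R,5R,6R)-3-bromo-5-(tert-butyldimethylsilyloxy)-2,2,6-trimethyloxan-6-yl]bicyclo[3.1.0]hexan-4′-ol (hydroxyl cis to the cyclopropane CH2) | CC1(C)O[C@](C)([C@@]23CC[C@H](O)[C@@H]2C3)[C@H](O[Si](C)(C)C(C)(C)C)C[C@H]1Br | intermediate
17 | (1′R,5′R)-1′-[(3R,5R,6R)-3-bromo-5-(tert-butyldimethylsilyloxy)-2,2,6-trimethyloxan-6-yl]bicyclo[3.1.0]hexan-4′-one | CC1(C)O[C@](C)([C@@]23CCC(=O)[C@@H]2C3)[C@H](O[Si](C)(C)C(C)(C)C)C[C@H]1Br | intermediate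
18 | (3R,5R,6R)-3-bromo-5-(tert-butyldimethylsilyloxy)-2,2,6-trimethyl-6-[(1′R,5′S)-4′-methylidenebicyclo[3.1.0]hexan-1′-yl]oxane | CC1(C)O[C@](C)([C@@]23CCC(=C)[C@@H]2C3)[C@H](O[Si](C)(C)C(C)(C)C)C[C@H]1Br | intermediate
19 | (3R,5R,6R)-3-bromo-2,2,6-trimethyl-6-[(1′R,5′S)-4′-methylidenebicyclo[3.1.0]hexan-1′-yl]oxan-5-ol (key-step precursor) | CC1(C)O[C@](C)([C@@]23CCC(=C)[C@@H]2C3)[C@H](O)C[C@H]1Br | intermediate
20 | C4′ tertiary cyclopropylcarbinyl cation of 19 (4′-methylbicyclo[3.1.0]hexan-4′-ylium) | CC1(C)O[C@](C)([C@@]23CC[C+](C)[C@@H]2C3)[C@H](O)C[C@H]1Br | intermediate (not isolated)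
21 | (3R,5R,6S)-3-bromo-6-[(1′R)-1′-hydroxy-4′-methylcyclohex-3′-en-1′-yl]-2,2,6-trimethyloxan-5-ol (key-step product) | CC1(C)O[C@](C)([C@@]2(O)CCC(C)=CC2)[C@H](O)C[C@H]1Br | intermediate
22 | (3R,5R,6S)-3-bromo-6-[(1′R,4′S,5′S)-5′-bromo-4′-methyl-7′-oxabicyclo[2.2.1]heptan-1′-yl]-2,2,6-trimethyloxan-5-ol (oxygen bridges C1′ and C4′; 5′-bromine endo, anti to the bridge) | CC1(C)O[C@](C)([C@@]23CC[C@](C)(O3)[C@@H](Br)C2)[C@H](O)C[C@H]1Br | intermediate
23 | (3R,5R,6S)-3-bromo-6-[(1′R,4′S,5′S)-5′-bromo-4′-chloro-1′-hydroxy-4′-methylcyclohexyl]-2,2,6-trimethyloxan-5-ol (CNP0244614.1) | CC1(C)O[C@](C)([C@@]2(O)CC[C@](C)(Cl)[C@@H](Br)C2)[C@H](O)C[C@H]1Br | target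

Total step count: 16.
Longest linear sequence: 14 steps (steps 1–3 and 6–16).

Steps most likely to fail

Step 14 (key step). Proton loss from cation 20 or from the ring-opened ion may outrun water capture at the crowded C1′, giving dienes. Ionisation without nucleophilic assistance would cost the C1′ configuration or allow a 1,2-shift towards C6. The fallback replaces intermolecular water by an internal oxygen nucleophile. It sets out from 19, whose C5 hydroxyl is acylated (Boc2O, DMAP, MeCN) to the tert-butyl carbonate F1. A catalytic Brønsted acid in anhydrous CH2Cl2 (CSA, 0 °C) then triggers the same protonation and C1′–C5′ cleavage. The carbonate carbonyl oxygen, held next to C1′, attacks anti to C5′ through a six-membered ring and isobutene is lost, which gives the cyclic carbonate F2. Methanolysis (K2CO3, MeOH) returns to the route at 21. Capture of cations by tert-butyl carbonates is established chemistry.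

Step 8. Closure may take the 5-exo course to a tetrahydrofuran, the bromine electrophile may attack the cyclopentene and set off a semipinacol shift of the allylic carbinol, or facial control at C3 may be poor. The fallback sets out from 13 and uses mercuricyclisation, which is more strongly Markovnikov and reversible. Hg(OCOCF3)2 (buffered, CH2Cl2, −20 °C) followed by aqueous NaBr should give the equatorial C3 alkylmercuric bromide F3. Brominolysis in pyridine (Br2, pyridine, 0 °C), which proceeds with retention, returns to the route at 14.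

Step 16. The Lewis acid may instead ionise the pyran C2–O bond, to which the equatorial C3 bromine is also anti-periplanar, or the C4′ cation may lose a proton before chloride arrives. The fallback leaves out the bridged ether and sets out from 21. The C1′ hydroxyl is converted into its chlorotitanium alkoxide (ClTi(Oi-Pr)3, CH2Cl2–hexane, −20 °C) and NBS is added. Titanium-bound chloride is then delivered across the ring to C4′ of the bromonium ion formed on the opposite face, while the titanated oxygen is too weakly nucleophilic to bridge. This is an alkoxide-directed bromochlorination that returns to the route at 23 without any new compound (F0).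

Further compounds
F1 | step 14 | tert-butyl (3R,5R,6R)-3-bromo-2,2,6-trimethyl-6-[(1′R,5′S)-4′-methylidenebicyclo[3.1.0]hexan-1′-yl]oxan-5-yl carbonate | CC1(C)O[C@](C)([C@@]23CCC(=C)[C@@H]2C3)[C@H](OC(=O)OC(C)(C)C)C[C@H]1Br
F2 | step 14 | cyclic carbonate of 21 joining the C5 and C1′ oxygens (1,3-dioxan-2-one spiro-fused to the cyclohexene at C1′) | CC1(C)O[C@](C)([C@@]2(O3)CCC(C)=CC2)[C@H](OC3=O)C[C@H]1Br
F3 | step 8 | C3 bromomercurio analogue of 14 (HgBr in place of the C3 bromine, same configuration) | CC1(C)O[C@](C)(C2=C[C@@H](O[Si](CC)(CC)CC)CC2)[C@H](O[Si](C)(C)C(C)(C)C)C[C@H]1[Hg]Br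
F0 | step 16 | none | none
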